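At the reading time of 6.0 d the earlier runs seemed not to go together: east held 40.2% of its charge as ring, while north, charged with less, held 26.9%, and west, charged with more, held 12.3%.

| flask | solid substrate | remark | time |
|---|---|---|---|
| north | 0.089 M | run made earlier |  |
| east | 0.45 M | run made earlier |  |
| west | 1.6 M | run made earlier |  |
| cedar | 0.12 M |  | 6.0 d |
| oak | 0.50 M |  | 6.0 d |
| alder | 1.5 M |  | 6.0 d |
| elm | 0.80 M |  | 6.0 d |
| ash | 1.0 M |  | 6.0 d |
| maple | 0.30 M |  | 6.0 d |

| run | time / d | ring / % | solid substrate / % |
|---|---|---|---|
| north | 1.67 | 54.7 | 0 |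
| north | 3.00 | 45.7 | 0.7 |
| north | 5.00 | 32.3 | 0.7 |
| north | 6.00 | 26.9 | 0 |
| east | 0.500 | 3.4 | 89.2 |
| east | 1.04 | 9.8 | 78.5 |
| east | 2.50 | 23.3 | 50.3 |
| east | 6.00 | 40.2 | 0 |
| west | 0.833 | 1.1 | 95.2 |
| west | 2.00 | 5.5 | 88.7 |
| west | 4.00 | 10.2 | 77.4 |
| west | 6.00 | 12.3 | 67.7 |

(standard deviation of a reading: 0.5 percentage points)

- ranking by amount of ring, in percent of the solid substrate charged, from high to low, at 6.0 d (cedar / oak / alder / elm / ash / maple)
- the same order at 30 h (cedar / oak / alder / elm / ash / maple)
- the amount of ring, in percent of the solid substrate charged of the flask you put first, at 6.0 d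
- the amount of ring, in percent of the solid substrate charged of the flask you put last, at 6.0 d

- as a solid, counted per litre of solution: solid substrate
- at the start none of the solid substrate is in solution
- what has only dissolved of solid substrate counts as not reacted

I cleared this up by watching the solid. West lost 0.0861 M d⁻¹ up to 6.00 d, and east lost 0.0895 M d⁻¹ up to 2.50 d. I took the west figure as the pace of the solid, the amount of solid substrate lost per day, which in these two runs was zero order in the charge. A charge divided by the pace gives its run-out time: 1.03 d for north, 5.22 d for east and 18.6 d for west. So north's ring fell from 54.7% at 1.67 d with 0% solid at its last reading, east's reckoned run-out came 0.780 d before its reading of 0% solid, and west still held 67.7% of its charge as solid.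

For the new flasks I reckoned run-out at 1.39 d for cedar, 3.48 d for maple, 5.80 d for oak, 9.29 d for elm, 11.6 d for ash and 17.4 d for alder. I put oak first at 6.0 d, because its run-out came later than maple's and north's ring had fallen with its solid at 0%. Cedar's run-out, the earliest, came after 30 h, so I ranked that reading by rising charge, the smallest charge first.

The forecast gave maple > oak > cedar > elm > ash > alder at 6.0 d and cedar > maple > oak > elm > ash > alder at 30 h, with 39.5% first and 13.1% last, and it differed from me at the head: “Oak runs out at about 5.5 d, giving about 38%. Maple runs out at about 3.3 d, giving about 39%, a near tie with oak.”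

The flasks gave oak > maple > cedar > elm > ash > alder at 6.0 d and cedar > maple > oak > elm > ash > alder at 30 h, with 40.3% first and 13.6% last.

    starting material → ring (k = 0.00131 min⁻¹)
    2 starting material → open dimer (k = 3.32 × 10⁻⁴ M⁻¹ min⁻¹)
    ring → over-reaction product (k = 1.92 × 10⁻⁴ min⁻¹)
    solid substrate ⇌ starting material, rate k4*(cs4 - [starting material]) while solid is left; crystals form when [starting material] > cs4 (solubility = 0.210 M, k = 3.43 × 10⁻⁴ min⁻¹)
    starting material ⇌ dormant form (K = 2.30, k = 5.68 × 10⁻⁴ min⁻¹)

Forecast and flask parted at the head: maple gave 33.6% and oak 40.3%. By the pace, maple's solid was gone at 3.48 d and oak's at 5.80 d, and both flasks showed 0% solid at 6.00 d. The neighbour of alder, charged with 0.90 M, has a run-out of 10.4 d, later than the reading, so the pace leaves 42.3% of its charge as solid at 6.0 d. That flask held 42.4% solid substrate and 22.7% ring.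

The runs were computed for substances that don't exist; scatter was added.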